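**Direct plan and its weak points**

A direct plan would make 3-(4-bromophenyl)-8-chloro-7-hydroxyisoflavone A1 by the deoxybenzoin method and cap it as the methyl ether A2. A2 would be coupled with 2,6-dimethoxyphenol A3 under copper catalysis to the diaryl ether A4, which would be demethylated to the triphenol A5. A5 would finally be acylated with 4-hydroxyphenylacetic acid A6 and the second pyranone closed in the same pot.
- The copper-catalysed ether coupling joins a di-ortho-substituted phenol to a chromenone in hot basic DMSO: the nucleophile is hindered and the pyranone ring can open.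
- The methylation and the triple BBr3 demethylation are protecting-group traffic that forms no bond of the skeleton.
- The last acylation and ring closure run in hot BF3·OEt2 on a free triphenol that already holds one finished isoflavone, so O-acylation, attack on the wrong ring and decomposition threaten all the material at the end.

**Retrosynthetic overview of the new route**

Both pyranone rings are cut at once: C3–C1' and O1–C2 of the chlorinated chromenone, and C3''–C1''' and O1''–C2'' of the second chromenone, lead back to the open-chain bis(2'-hydroxychalcone) 10.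
In 10 each aryl ring still sits on the carbon that becomes C2 or C2''; a double oxidative 1,2-aryl shift moves both rings to C3 and C3'', and acid then closes ring C and ring C'' together and removes the MOM groups.
The hindered C8''–O–C4' ether is made early by SNAr on 4-fluorobenzaldehyde, whose formyl carbon first activates the displacement and later becomes C2 of the chlorinated ring.
No heterocycle exists before the last step, so no chromenone meets base or copper, no methyl ether needs BBr3, and no Friedel–Crafts acylation is run on an advanced polyphenol.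

Key step: step 7

Remark on the chemistry: the target has no stereocentre. The two CH centres of the unisolated bis-acetal 11 form without control and vanish on ring closure. Compounds 1, 3, 5 and 7 are taken as commercial.

**Route**

Step 1
Reactants: 1 gallacetophenone, 1-(2,3,4-trihydroxyphenyl)ethan-1-one
Product: 2 1-[2,3-dihydroxy-4-(methoxymethoxy)phenyl]ethan-1-one
Conditions: MOMCl (1.0 equiv), K2CO3 (1.0 equiv), acetone, 0 °C to rt, argon
Reagents that add atoms: chloromethyl methyl ether, COCCl
Why: Williamson-type O-alkylation with one equivalent of base should take the most acidic phenol, the 4-OH para to the acetyl group, because the 2-OH is held in a hydrogen bond to the carbonyl and the 3-OH is the least acidic, the order that stepwise alkylation of gallacetophenone follows.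

Step 2
Reactants: 2 1-[2,3-dihydroxy-4-(methoxymethoxy)phenyl]ethan-1-one; 3 4-(methoxymethoxy)benzaldehyde
Product: 4 (2E)-1-[2,3-dihydroxy-4-(methoxymethoxy)phenyl]-3-[4-(methoxymethoxy)phenyl]prop-2-en-1-one
Conditions: KOH (50% aq.), EtOH, rt, argon; AcOH to pH 6 at 0 °C
Reagents that add atoms: none
Why: Claisen–Schmidt (crossed aldol) condensation between the only enolisable ketone and a non-enolisable aldehyde, with E1cB dehydration giving the conjugated E-enone as the thermodynamic product; the MOM acetals are stable to hydroxide and argon protects the catecholate from air.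

Step 3
Reactants: 4 (2E)-1-[2,3-dihydroxy-4-(methoxymethoxy)phenyl]-3-[4-(methoxymethoxy)phenyl]prop-2-en-1-one; 5 4-fluorobenzaldehyde
Product: 6 4-{2-hydroxy-6-(methoxymethoxy)-3-[(2E)-3-[4-(methoxymethoxy)phenyl]prop-2-enoyl]phenoxy}benzaldehyde
Conditions: K2CO3 (1.5 equiv), DMSO, 90 °C, argon
Reagents that add atoms: none
Why: SNAr by addition–elimination through a Meisenheimer complex stabilised by the para-formyl group, with fluoride as leaving group; the 3'-phenoxide should react because the 2'-OH is chelated to the enone carbonyl and shielded (the 2-OH of gallacetophenone is likewise spared in alkylations), and the chalcone has no enolisable C–H that could condense with the aldehyde.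

Step 4
Reactants: 7 2-chlororesorcinol (2-chlorobenzene-1,3-diol)
Product: 8 1-(3-chloro-2,4-dihydroxyphenyl)ethan-1-one
Conditions: AcOH (1.2 equiv), BF3·OEt2 (as medium), 90 °C; then aq. NaOAc
Reagents that add atoms: acetic acid, CC(=O)O
Why: Friedel–Crafts C-acylation (Nencki type, through the aryl acetate and its boron chelate) at C4 of the resorcinol, ortho and para to the two OH groups; C4 and C6 are equivalent and the ketone formed deactivates the ring against a second acylation.

Step 5
Reactants: 8 1-(3-chloro-2,4-dihydroxyphenyl)ethan-1-one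
Product: 9 1-[3-chloro-2-hydroxy-4-(methoxymethoxy)phenyl]ethan-1-one
Conditions: MOMCl (1.1 equiv), K2CO3, acetone, rt
Reagents that add atoms: chloromethyl methyl ether, COCCl
Why: Williamson-type O-alkylation of the free, more acidic 4-OH, while the 2-OH, chelated to the acetyl group and flanked by chlorine, stays untouched and remains available for the later ring closure.

Step 6
Reactants: 6 4-{2-hydroxy-6-(methoxymethoxy)-3-[(2E)-3-[4-(methoxymethoxy)phenyl]prop-2-enoyl]phenoxy}benzaldehyde; 9 1-[3-chloro-2-hydroxy-4-(methoxymethoxy)phenyl]ethan-1-one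
Product: 10 (2E)-1-[3-chloro-2-hydroxy-4-(methoxymethoxy)phenyl]-3-(4-{2-hydroxy-6-(methoxymethoxy)-3-[(2E)-3-[4-(methoxymethoxy)phenyl]prop-2-enoyl]phenoxy}phenyl)prop-2-en-1-one
Conditions: KOH (aq.), EtOH/THF, 0 °C to rt, argon; AcOH to pH 6 at 0 °C
Reagents that add atoms: none
Why: Claisen–Schmidt condensation in which 9 is the only enolisable partner and the formyl group of 6 the most electrophilic site, the enone already present being deactivated towards Michael addition as its 2'-phenoxide (a vinylogous carboxylate); E1cB dehydration should give the second E-enone.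

Step 7
Reactants: 10 (2E)-1-[3-chloro-2-hydroxy-4-(methoxymethoxy)phenyl]-3-(4-{2-hydroxy-6-(methoxymethoxy)-3-[(2E)-3-[4-(methoxymethoxy)phenyl]prop-2-enoyl]phenoxy}phenyl)prop-2-en-1-one
Product: 12 bisoflavolin J, via bis-acetal 11 (not isolated)
Conditions: Tl(NO3)3·3H2O (2.4 equiv), MeOH/HC(OMe)3 (3:1), rt; filter; then 10% aq. HCl, MeOH, 60 °C
Reagents that add atoms: none
Why: Trivalent thallium adds to each enone C=C in methanol (oxythallation, methoxy at the benzylic carbon, thallium at the carbon next to the carbonyl), the benzylic aryl group then shifts to the thallium-bearing carbon through a phenonium ion as monovalent thallium leaves, and methanol traps the oxocarbenium ion to give the bis(keto acetal) 11, in which the C3–C1' and C3''–C1''' bonds of the target exist. Aqueous HCl in methanol then ionises each acetal, the ortho-phenol adds to the oxocarbenium carbon and methanol is lost, which closes ring C (O1–C2) and ring C'' (O1''–C2'') each in a 6-exo-trig mode, and the same acid cleaves the three MOM acetals. The closest known reaction type is the Tl(NO3)3 oxidative rearrangement of 2'-hydroxychalcones to isoflavones, the laboratory copy of the biosynthetic 1,2-aryl shift, run here on two enones of one molecule. No stereocentre remains, since the two CH centres of 11 become the sp2 carbons C3 and C3''. The step needs aryl migration to win over attack of the free 2'-OH on the thallated carbon (aurone formation), which the para-oxygen donor on each migrating ring (OMOM on one, aryloxy on the other) secures by stabilising the phenonium ion. It also needs the phenols to resist the oxidant, which the MOM groups and the chelated, acyl-deactivated 2'-OH groups secure.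

**Compound list**

1 | gallacetophenone, 1-(2,3,4-trihydroxyphenyl)ethan-1-one | CC(=O)c1ccc(O)c(O)c1O | starting material
2 | 1-[2,3-dihydroxy-4-(methoxymethoxy)phenyl]ethan-1-one | CC(=O)c1ccc(OCOC)c(O)c1O | intermediate
3 | 4-(methoxymethoxy)benzaldehyde | COCOc1ccc(C=O)cc1 | starting material
4 | (2E)-1-[2,3-dihydroxy-4-(methoxymethoxy)phenyl]-3-[4-(methoxymethoxy)phenyl]prop-2-en-1-one | COCOc1ccc(/C=C/C(=O)c2ccc(OCOC)c(O)c2O)cc1 | intermediate
5 | 4-fluorobenzaldehyde | O=Cc1ccc(F)cc1 | starting material
6 | 4-{2-hydroxy-6-(methoxymethoxy)-3-[(2E)-3-[4-(methoxymethoxy)phenyl]prop-2-enoyl]phenoxy}benzaldehyde | COCOc1ccc(/C=C/C(=O)c2ccc(OCOC)c(Oc3ccc(C=O)cc3)c2O)cc1 | intermediate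
7 | 2-chlororesorcinol (2-chlorobenzene-1,3-diol) | Oc1cccc(O)c1Cl | starting material
8 | 1-(3-chloro-2,4-dihydroxyphenyl)ethan-1-one | CC(=O)c1ccc(O)c(Cl)c1O | intermediate
9 | 1-[3-chloro-2-hydroxy-4-(methoxymethoxy)phenyl]ethan-1-one | CC(=O)c1ccc(OCOC)c(Cl)c1O | intermediate
10 | (2E)-1-[3-chloro-2-hydroxy-4-(methoxymethoxy)phenyl]-3-(4-{2-hydroxy-6-(methoxymethoxy)-3-[(2E)-3-[4-(methoxymethoxy)phenyl]prop-2-enoyl]phenoxy}phenyl)prop-2-en-1-one | COCOc1ccc(/C=C/C(=O)c2ccc(OCOC)c(Oc3ccc(/C=C/C(=O)c4ccc(OCOC)c(Cl)c4O)cc3)c2O)cc1 | intermediate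
11 | 1-[3-chloro-2-hydroxy-4-(methoxymethoxy)phenyl]-2-(4-{3-[3,3-dimethoxy-2-[4-(methoxymethoxy)phenyl]propanoyl]-2-hydroxy-6-(methoxymethoxy)phenoxy}phenyl)-3,3-dimethoxypropan-1-one (mixture of stereoisomers) | COCOc1ccc(C(C(OC)OC)C(=O)c2ccc(OCOC)c(Oc3ccc(C(C(OC)OC)C(=O)c4ccc(OCOC)c(Cl)c4O)cc3)c2O)cc1 | intermediate (not isolated)
12 | bisoflavolin J, 8-chloro-7-hydroxy-3-(4-{[7-hydroxy-3-(4-hydroxyphenyl)-4-oxo-4H-chromen-8-yl]oxy}phenyl)-4H-chromen-4-one | O=c1c(-c2ccc(Oc3c(O)ccc4c(=O)c(-c5ccc(O)cc5)coc34)cc2)coc2c(Cl)c(O)ccc12 | target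

**Step count and risks**

Total steps: 7. Longest linear sequence: 5 (steps 1, 2, 3, 6, 7).

Steps most likely to fail:

1. Step 7. The aryloxy-substituted ring of the chlorinated half may migrate more slowly than the MOM-oxyphenyl ring, so that the free 2'-OH attacks the thallated carbon instead. Nitric acid set free may also strip MOM groups early and expose phenols to the oxidant. The fallback sets out from 10 and places ring closure before the aryl shift. NaOAc in refluxing EtOH should convert both 2'-hydroxychalcone units by intramolecular oxa-Michael addition into the bis-flavanone 8-chloro-7-(methoxymethoxy)-2-[4-({7-(methoxymethoxy)-2-[4-(methoxymethoxy)phenyl]-4-oxochroman-8-yl}oxy)phenyl]chroman-4-one F1, which holds no free phenol. PhI(OH)OTs (trivalent iodine) in MeCN at 60 °C should then effect the known flavanone-to-isoflavone 2,3-aryl shift in both halves to give the tris-MOM ether 8-chloro-7-(methoxymethoxy)-3-[4-({7-(methoxymethoxy)-3-[4-(methoxymethoxy)phenyl]-4-oxo-4H-chromen-8-yl}oxy)phenyl]-4H-chromen-4-one F2. HCl in MeOH cleaves the MOM groups and the fallback returns at 12.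

2. Step 3. The doubly ortho-flanked phenoxide may add too slowly to the fluoroarene at a temperature the hydroxychalcone tolerates, so that cyclisation to the flavanone, arylation at the 2'-oxygen or base-induced decomposition take over. The fallback sets out from 4 and uses ligand coupling at trivalent iodine at room temperature. The reagent is (4-formylphenyl)(2,4,6-trimethoxyphenyl)iodonium 4-methylbenzenesulfonate F3, made from 4-iodobenzaldehyde, mCPBA, TsOH·H2O and 1,3,5-trimethoxybenzene. With K2CO3 in MeCN it should transfer the electron-poor formylphenyl group to the 3'-phenoxide, the trimethoxyphenyl ring leaving as the aryl iodide, and the fallback returns at 6.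

3. Step 6. Hydroxide may reverse the first condensation (retro-aldol cleavage of the enone already present), or the enolate of 9 may add to that enone in a Michael reaction, so that scrambled chalcones form. The fallback sets out from 9 and replaces the aldol condensation by an olefination under neutral conditions. Bromination at the methyl group with PhNMe3Br3 in THF at 0 °C should give 2-bromo-1-[3-chloro-2-hydroxy-4-(methoxymethoxy)phenyl]ethan-1-one F4. PPh3 in toluene should give {2-[3-chloro-2-hydroxy-4-(methoxymethoxy)phenyl]-2-oxoethyl}triphenylphosphonium bromide F5, and aqueous Na2CO3 the stabilised ylide 1-[3-chloro-2-hydroxy-4-(methoxymethoxy)phenyl]-2-(triphenyl-λ5-phosphanylidene)ethan-1-one F6. Wittig reaction of F6 with aldehyde 6 in toluene at 80 °C should give the E-enone, and the fallback returns at 10.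

**Further compounds**

F1 | step 7 | 8-chloro-7-(methoxymethoxy)-2-[4-({7-(methoxymethoxy)-2-[4-(methoxymethoxy)phenyl]-4-oxochroman-8-yl}oxy)phenyl]chroman-4-one (mixture of diastereomers) | COCOc1ccc(C2CC(=O)c3ccc(OCOC)c(Oc4ccc(C5CC(=O)c6ccc(OCOC)c(Cl)c6O5)cc4)c3O2)cc1
F2 | step 7 | 8-chloro-7-(methoxymethoxy)-3-[4-({7-(methoxymethoxy)-3-[4-(methoxymethoxy)phenyl]-4-oxo-4H-chromen-8-yl}oxy)phenyl]-4H-chromen-4-one | COCOc1ccc(-c2coc3c(Oc4ccc(-c5coc6c(Cl)c(OCOC)ccc6c5=O)cc4)c(OCOC)ccc3c2=O)cc1
F3 | step 3 | (4-formylphenyl)(2,4,6-trimethoxyphenyl)iodonium 4-methylbenzenesulfonate | O=Cc1ccc([I+]c2c(OC)cc(OC)cc2OC)cc1.Cc1ccc(S(=O)(=O)[O-])cc1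
F4 | step 6 | 2-bromo-1-[3-chloro-2-hydroxy-4-(methoxymethoxy)phenyl]ethan-1-one | O=C(CBr)c1ccc(OCOC)c(Cl)c1O
F5 | step 6 | {2-[3-chloro-2-hydroxy-4-(methoxymethoxy)phenyl]-2-oxoethyl}triphenylphosphonium bromide | O=C(C[P+](c1ccccc1)(c1ccccc1)c1ccccc1)c1ccc(OCOC)c(Cl)c1O.[Br-]
F6 | step 6 | 1-[3-chloro-2-hydroxy-4-(methoxymethoxy)phenyl]-2-(triphenyl-λ5-phosphanylidene)ethan-1-one | O=C(C=P(c1ccccc1)(c1ccccc1)c1ccccc1)c1ccc(OCOC)c(Cl)c1O
A1 | direct plan | 3-(4-bromophenyl)-8-chloro-7-hydroxy-4H-chromen-4-one | O=c1c(-c2ccc(Br)cc2)coc2c(Cl)c(O)ccc12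
A2 | direct plan | 3-(4-bromophenyl)-8-chloro-7-methoxy-4H-chromen-4-one | COc1ccc2c(=O)c(-c3ccc(Br)cc3)coc2c1Cl
A3 | direct plan | 2,6-dimethoxyphenol | COc1cccc(OC)c1O
A4 | direct plan | 8-chloro-3-[4-(2,6-dimethoxyphenoxy)phenyl]-7-methoxy-4H-chromen-4-one | COc1ccc2c(=O)c(-c3ccc(Oc4c(OC)cccc4OC)cc3)coc2c1Cl
A5 | direct plan | 8-chloro-3-[4-(2,6-dihydroxyphenoxy)phenyl]-7-hydroxy-4H-chromen-4-one | Oc1ccc2c(=O)c(-c3ccc(Oc4c(O)cccc4O)cc3)coc2c1Cl
A6 | direct plan | 4-hydroxyphenylacetic acid | OC(=O)Cc1ccc(O)cc1
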